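In the early hours the coupling partner has two takers in each flask, the protic impurity and the substrate, and what reaches the substrate becomes open intermediate, which then feeds product and trapped intermediate.

the same everywhere: capture agent 4.55 mM; protic impurity 0.0273 M; time 4.0 d

| run | substrate | coupling partner | remark | temperature |
|---|---|---|---|---|
| amber | 0.091 M | 0.0910 M (fed, over 20 h) | the addition at 90 °C, then warmed to 110 °C; the feed brings no volume worth counting |  |
| blue | 0.091 M (fed, over 20 h) | 0.0910 M | all else is in the flask from the start; the feed brings no volume worth counting | 110 °C |
| grey | 0.091 M | 0.0910 M (in portions, 5, over 20 h) | first portion at the start, last at 20 h | 110 °C |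
| red | 0.091 M | 0.0910 M (fed, over 20 h) | all else is in the flask from the start; the feed brings no volume worth counting | 110 °C |

    substrate + coupling partner → open intermediate + released group (k1 = 1.05 L mol⁻¹ h⁻¹, Ea1 = 72.0 kJ mol⁻¹)
    open intermediate ⇌ product (K2 = 6.9, k2 = 0.0731 h⁻¹, Ea2 = 120 kJ mol⁻¹, ΔH2 = 5.00 kJ mol⁻¹)
    open intermediate + capture agent → trapped intermediate (k3 = 0.868 L mol⁻¹ h⁻¹, Ea3 = 100 kJ mol⁻¹)
    coupling partner + protic impurity → quenched reagent (k4 = 108 L mol⁻¹ h⁻¹, Ea4 = 73.0 kJ mol⁻¹)
    (constants at 110 °C)

- the constants hold at 110 °C; other temperatures follow from the activation energies and enthalpies

1. the flask with the highest share of product in product plus trapped intermediate ("all alike" if they lie within 1.5 percentage points) (amber / blue / grey / red / all alike)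
2. share of product in product plus trapped intermediate at the end, amber
3. share of product in product plus trapped intermediate at the end, blue
4. share of product in product plus trapped intermediate at the end, grey
5. share of product in product plus trapped intermediate at the end, red

- Begin with the end state. The protic impurity takes coupling partner at 2.95 h⁻¹, faster than the substrate does at 0.0955 h⁻¹, so in this reckoning the step's constant 108 L mol⁻¹ h⁻¹ need not be known closely, and the coupling partner, the limiting reagent, leaves a pool of 70.0% of the substrate charge.
- If you wait long enough, the capture agent can hold 5.00% of the charge, and the rest of the pool divides 6.9 to one between product and open intermediate, which puts the share at 91.9%. That figure is the reckoned share with the capture agent fully taken, and the question becomes how far trapping has gone by the end of the run.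
- Trapping is pseudo-first-order in capture agent, so the quantity to carry is the trapping exposure θ, the trapping constant times the open intermediate summed over time, which leaves the fraction e^-θ of the capture agent.
- I take the pool as delivered by the end of the feed, a simplification, so that open intermediate stands at its equilibrium part of the pool for about 76.0 h, and its excess while product builds is worth a further 82.4 h, the equilibrium constant over the relaxation rate, which makes the effective time 158 h. Of this, the relaxation term is about half, so you need 0.0731 h⁻¹, 6.9 and 0.868 L mol⁻¹ h⁻¹ well, whereas the feed time is 12.7% of it, so the timing of delivery, which 1.05 L mol⁻¹ h⁻¹ and amber's cooler feed alter, counts for less.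
- My number is θ = 1.11, which gives trapped intermediate 3.35% and product 58.2% of the charge, a share of 94.6%. Delaying delivery by a whole feed time shortens the effective time and moves this by about 0.4 percentage points, less than the margin, so I expect the flasks to count as alike.
- The forecast gave 95% for amber, 94.8% for blue, 94.8% for grey and 94.9% for red, hence all alike, on the ground “The addition mode only shifts the timing”.
- The simulation gives 94.8% for amber, 94.7% for blue, 94.7% for grey and 94.7% for red, so all alike.
- In amber the relaxation half-life of open intermediate and product at the later temperature, 0.345 d, is short against the 4.0 d of the run, and 39% of the capture agent is left at the end, where e^-θ gave 33.0%. My reckoning took the pool as delivered by the end of the feed, whereas in amber half of the first step's turnover up to the end of the run is done at 1.10 d, later than the 20 h of the feed.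
- Take the neighbour, amber with 0.018 M of capture agent. Carrying over the same θ gives trapped intermediate 13.3% and product 49.6% of the charge, a share of 78.9%; the computed neighbour holds 11.2% of trapped intermediate and 48.5% of product, a share of 81.3%.

The constants used here were chosen freely.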